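**Retrosynthetic overview** (disconnections listed in the order the bonds are made)
1. C8–O(aryl) ether: dihydroconiferyl alcohol (1) + ethyl O-tosyl-L-lactate (2) → aryloxy ester (3) by SN2 with inversion; C8 is bought in the lactate.
2. Redox adjustment: ester 3 → α-aryloxy aldehyde (4).
3. C7–C(aryl) bond (key step, visible-light Cr/Ni arylation): 4 + 5-iodo-1,2,3-trimethoxybenzene (5) → target (6); C7 is set by C8 (Felkin–Anh), all catalysts achiral.
4. Rings: none are formed; both benzene rings are purchased intact.

Assumption: compounds 1, 2 and 5 are treated as catalogue items (2 is the bulk tosylate of ethyl L-lactate). The target is the erythro (7S,8R) isomer, i.e. (1S,2R) by IUPAC numbering.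

**Step 1**
Reactants: 1, 4-(3-hydroxypropyl)-2-methoxyphenol (dihydroconiferyl alcohol); 2, ethyl (S)-2-(tosyloxy)propanoate
Product: 3, ethyl (R)-2-[4-(3-hydroxypropyl)-2-methoxyphenoxy]propanoate
Conditions: K2CO3 (1.5 equiv), MeCN, 60 °C
Reagents that add atoms: none beyond the numbered reactants (2: ethyl (S)-2-(tosyloxy)propanoate, CCOC(=O)[C@H](C)OS(=O)(=O)c1ccc(C)cc1)
Why: Williamson ether synthesis; the phenoxide displaces the secondary tosylate by SN2 with inversion (S → R at the future C8), and carbonate deprotonates only the phenol, so the primary alcohol is not alkylated.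

**Step 2**
Reactants: 3, ethyl (R)-2-[4-(3-hydroxypropyl)-2-methoxyphenoxy]propanoate
Product: 4, (R)-2-[4-(3-hydroxypropyl)-2-methoxyphenoxy]propanal
Conditions: DIBAL-H (2.2 equiv), CH2Cl2, −78 °C; MeOH, then aq. Rochelle salt; used crude at once
Reagents that add atoms: none (hydride only)
Why: Partial ester reduction with DIBAL; the first equivalent is consumed by the free OH, and the α-aryloxy-chelated aluminium hemiacetal survives at −78 °C and releases the aldehyde only on quench, so C8 is untouched under these non-basic conditions.

**Step 3**
Reactants: 4, (R)-2-[4-(3-hydroxypropyl)-2-methoxyphenoxy]propanal; 5, 5-iodo-1,2,3-trimethoxybenzene (1.5 equiv)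
Product: 6, (1S,2R)-2-[4-(3-hydroxypropyl)-2-methoxyphenoxy]-1-(3,4,5-trimethoxyphenyl)propan-1-ol (target)
Conditions: 4CzIPN (2 mol%), CrCl3·3THF (10 mol%), NiCl2·glyme/neocuproine (2 mol%), Hantzsch ester (1.5 equiv), degassed DMF, 450 nm LEDs, 10 °C
Reagents that add atoms: none beyond the numbered reactants (5: COc1cc(I)cc(OC)c1OC); the Hantzsch ester supplies only electrons and H
Why: Proposed new method: a light-driven Cr/Ni-catalysed Nozaki–Hiyama–Kishi-type arylation in which reductively quenched 4CzIPN (Hantzsch ester as terminal 2e⁻/H⁺ donor) reduces Cr(III) to Cr(II) and Ni(II) to Ni(0), Ni(0) inserts into the C–I bond of 5, the aryl group transfers from Ni(II) to Cr(III), and the non-basic, poorly chelating aryl–Cr(III) species adds to aldehyde 4 through a polar Felkin–Anh transition state (C8–OAr anti to the incoming aryl, which passes C8–H rather than CH3), converting 8R into 7S (erythro), while the Hantzsch pyridinium protonates the Cr(III) alkoxide so Cr turns over without a silyl chloride and the free primary OH is tolerated; the closest known reactions are the metal-reductant and electrochemical Ni/Cr NHK couplings of aryl/alkenyl halides with aldehydes and the photoredox Cr-catalysed allylation of aldehydes.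

**Compound list**
1 | 4-(3-hydroxypropyl)-2-methoxyphenol (dihydroconiferyl alcohol) | COc1cc(CCCO)ccc1O | starting material
2 | ethyl (S)-2-(tosyloxy)propanoate (ethyl O-tosyl-L-lactate) | CCOC(=O)[C@H](C)OS(=O)(=O)c1ccc(C)cc1 | starting material
3 | ethyl (R)-2-[4-(3-hydroxypropyl)-2-methoxyphenoxy]propanoate | CCOC(=O)[C@@H](C)Oc1ccc(CCCO)cc1OC | intermediate
4 | (R)-2-[4-(3-hydroxypropyl)-2-methoxyphenoxy]propanal | O=C[C@@H](C)Oc1ccc(CCCO)cc1OC | intermediate
5 | 5-iodo-1,2,3-trimethoxybenzene | COc1cc(I)cc(OC)c1OC | starting material
6 | (1S,2R)-2-[4-(3-hydroxypropyl)-2-methoxyphenoxy]-1-(3,4,5-trimethoxyphenyl)propan-1-ol (erythro, 7S,8R) | COc1cc(CCCO)ccc1O[C@H](C)[C@@H](O)c1cc(OC)c(OC)c(OC)c1 | target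

**Total steps:** 3. **Longest linear sequence:** 3.

**Steps most likely to fail (the route has only three, ranked by risk)**
1. Step 3 (proposed new step). Risks: inefficient aryl transfer to Cr or poor Cr turnover under photoredox conditions (giving ArH or biaryl), and only moderate Felkin selectivity (expected roughly 5:1 or better; the threo isomer would be removed by chromatography). Fallback (known chemistry, different approach): convert ester 3 to its Weinreb amide, add 3,4,5-trimethoxyphenylmagnesium bromide to give the α-aryloxy aryl ketone, and reduce under chelation control with Zn(BH4)2, which delivers the same erythro (7S,8R) alcohol.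
2. Step 2. Risks: over-reduction to the diol, hemiacetal oligomers from the free OH, or epimerisation of the α-aryloxy aldehyde on handling. Fallback: carry the side chain masked as an allyl group by starting from eugenol (4-allyl-2-methoxyphenol) in place of 1, so no free OH is present through the sequence, and reveal the 3-hydroxypropyl group at the end by 9-BBN hydroboration/oxidation.
3. Step 1. Risks: partial loss of ee through base-mediated enolisation of 3, or E2 elimination of the tosylate. Fallback: form the C8–O bond by Mitsunobu reaction (PPh3, DIAD) of ethyl (S)-lactate with eugenol, which gives clean inversion under neutral conditions, with the same late hydroboration to install the primary alcohol.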